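**Plan**
- Numbering: ring B is C1 (CH2OAc, C20)–C2–C3–C4 (side chain from C11); the arene is C4a–C8a with CO2H on C6 and OAc on C8. The target is (1R,4S,11S).
- Cuts, last to first: C13–C14 and C11–C12 of the chain, then C4–C11, then the C1–C2 bond of ring B, then the aryl–C1 and aryl–C4 bonds on a 4-bromo-3,5-dihydroxybenzoate.
- Enabling feature: C1 is benzylic and carries C20 at the carboxyl level. C20, C1, C8a, C4a, C4 and an oxygen therefore form an isochroman-3-one whose enolisable carbon is C1 and whose carbinol carbon C4 holds the vinyl group C3=C2. Its silyl ketene acetal is a ring-locked allyl vinyl ether.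
- Forward: the arene is functionalised (C8a–C1 by zinc enolate arylation, C4a–C4 by carbonylation), the lactone closes on vinyl addition, ring B closes by the [3,3] shift, and the chain is grown from the new C3=C4 alkene in three boron-based steps.
- Stereochemistry: the carbinol centre comes from a (−)-DAIB-catalysed vinylzinc addition and is transferred to C1. C4 comes from hydrocupration anti to the C1 substituent. C11 comes from a (−)-sparteine-derived lithiated carbenoid, independent of C4.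

Key step: step 7

Remark: TIPS = tri(propan-2-yl)silyl, TBS = tert-butyldimethylsilyl, Bpin = 4,4,5,5-tetramethyl-1,3,2-dioxaborolan-2-yl. From compound 15 on, names use naphthalene-2-carboxylate numbering, in which target C1, C4 and C8 are C5, C8 and C4.

**Step 1**
Reactants: 1 4-bromo-3,5-dihydroxybenzoic acid
Product: 2 tert-butyl 4-bromo-3,5-dihydroxybenzoate
Conditions: Me2NCH(OtBu)2 (4 equiv), PhMe, 80 °C
Reagents that add atoms: N,N-dimethylformamide di-tert-butyl acetal, CN(C)C(OC(C)(C)C)OC(C)(C)C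
Why: The amide acetal alkylates the carboxylic acid in preference to the less acidic phenols (neutral tert-butyl esterification), and the tert-butyl ester is chosen because it must later resist LiN(iPr)2 and organolithium-derived boronate chemistry.

**Step 2**
Reactants: 2 tert-butyl 4-bromo-3,5-dihydroxybenzoate
Product: 3 tert-butyl 4-bromo-3-hydroxy-5-(TIPS-oxy)benzoate
Conditions: iPr3SiCl (1.0 equiv), imidazole, DMF, 0 °C; recovered 2 and bis-silyl ether are recycled
Reagents that add atoms: chlorotri(propan-2-yl)silane, CC(C)[Si](Cl)(C(C)C)C(C)C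
Why: Imidazole-promoted silylation of a phenol; the two hydroxyl groups of 2 are homotopic, so mono-protection is a matter of stoichiometry and raises no regiochemical question.

**Step 3**
Reactants: 3 tert-butyl 4-bromo-3-hydroxy-5-(TIPS-oxy)benzoate
Product: 4 tert-butyl 4-bromo-3-(TIPS-oxy)-5-(trifluoromethylsulfonyloxy)benzoate
Conditions: Tf2O, pyridine, CH2Cl2, 0 °C
Reagents that add atoms: trifluoromethanesulfonic anhydride, O=S(=O)(OS(=O)(=O)C(F)(F)F)C(F)(F)F
Why: Sulfonylation of the remaining phenol turns that oxygen into a leaving group for the later carbonylation at the future C4a.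

**Step 4**
Reactants: 4 tert-butyl 4-bromo-3-(TIPS-oxy)-5-(trifluoromethylsulfonyloxy)benzoate; 5 ethyl bromoacetate
Product: 6 tert-butyl 4-(2-ethoxy-2-oxoethyl)-3-(TIPS-oxy)-5-(trifluoromethylsulfonyloxy)benzoate
Conditions: 5, Zn, THF, 40 °C (gives BrZnCH2CO2Et); then 4, Pd2(dba)3 (2 mol%), P(tBu)3 (4 mol%), THF, 25–45 °C
Reagents that add atoms: none
Why: Negishi-type α-arylation of a Reformatsky reagent; monoligated zerovalent palladium with P(tBu)3 inserts into the C–Br bond in preference to C–OTf, and the neutral zinc enolate leaves the triflate, the silyl ether and both esters alone while delivering the future C1–C20 unit.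

**Step 5**
Reactants: 6 tert-butyl 4-(2-ethoxy-2-oxoethyl)-3-(TIPS-oxy)-5-(trifluoromethylsulfonyloxy)benzoate
Product: 7 tert-butyl 4-(2-ethoxy-2-oxoethyl)-3-formyl-5-(TIPS-oxy)benzoate
Conditions: Pd(OAc)2 (5 mol%), dppp (5 mol%), CO (1 atm), Et3SiH, Et3N, DMF, 70 °C
Reagents that add atoms: carbon monoxide, [C-]#[O+]
Why: Reductive carbonylation of the aryl triflate (oxidative addition, CO insertion, hydride transfer from the silane to the acylpalladium) gives the aldehyde carbon that becomes C4.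

**Step 6**
Reactants: 7 tert-butyl 4-(2-ethoxy-2-oxoethyl)-3-formyl-5-(TIPS-oxy)benzoate; 8 vinylmagnesium bromide
Product: 10 tert-butyl (1S)-1-ethenyl-3-oxo-5-(TIPS-oxy)-3,4-dihydro-1H-isochromene-7-carboxylate, via zinc alkoxide of the (S)-hydroxy ester 9 (not isolated)
Conditions: 8, ZnCl2, Et2O, then 1,4-dioxane, filtration (gives Zn(CH=CH2)2); 7, (−)-DAIB (10 mol%), PhMe, −20 → 25 °C; then PPTS (cat.), 25 °C
Reagents that add atoms: none
Why: Amino-alcohol-catalysed, ligand-accelerated addition of the alkenylzinc reagent to the aryl aldehyde; (−)-DAIB directs vinyl transfer to the Si face to give the (S)-carbinol, whose oxygen then closes the six-membered lactone on the neighbouring ethyl ester (6-exo-trig acyl substitution).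

**Step 7**
Reactants: 10 tert-butyl (1S)-1-ethenyl-3-oxo-5-(TIPS-oxy)-3,4-dihydro-1H-isochromene-7-carboxylate
Product: 13 (1R)-6-(tert-butoxycarbonyl)-8-(TIPS-oxy)-1,2-dihydronaphthalene-1-carboxylic acid, via silyl ketene acetal 11 (not isolated), via trimethylsilyl ester 12 (not isolated)
Conditions: Me3SiCl/Et3N (premixed), THF, −78 °C, then LiN(iPr)2 (1.1 equiv); −78 → 25 °C, then PhMe, 80 °C; aqueous citric acid work-up
Reagents that add atoms: none
Why: Internal-quench enolisation of the benzylic lactone methylene gives the endocyclic O-silyl ketene acetal 11, in which the enol ether carbon, the ring oxygen, the carbinol carbon and its vinyl group make up an allyl vinyl ether locked in one ring. A concerted suprafacial [3,3] shift through a boat, bicyclo[2.2.2]octane-like transition state with the vinyl group pseudoaxial bonds the ketene-acetal carbon to the vinyl terminus (the C1–C2 bond) and breaks the benzylic–allylic C–O bond, giving silyl ester 12 and, after work-up, acid 13; the closest known reaction type is the Ireland–Claisen ring contraction of alkenyl lactone silyl ketene acetals to cycloalkenecarboxylic acids. Ring B closes as a six-membered carbocycle by this bridging closure across the 1,4-positions of the lactone, which opens as the carbocycle forms, and the new C3=C4 alkene is necessarily cis and conjugated with the arene. The C1 stereocentre is controlled by chirality transfer: the tether lets the vinyl terminus reach only the face of the ketene acetal on which the vinyl group sits, so the (1S)-carbinol is given up for (1R)-C1. The step needs O- over C-silylation, a concerted instead of an ionising pathway, and no later deprotonation of the doubly activated C1–H; the −78 °C internal quench, the poor cation-stabilising power of the ester-bearing arene and the use of only a slight excess of base are the safeguards.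

**Step 8**
Reactants: 13 (1R)-6-(tert-butoxycarbonyl)-8-(TIPS-oxy)-1,2-dihydronaphthalene-1-carboxylic acid
Product: 15 tert-butyl (5R)-5-(hydroxymethyl)-4-(TIPS-oxy)-5,6-dihydronaphthalene-2-carboxylate, via isobutyl carbonic anhydride 14 (not isolated)
Conditions: iBuOCOCl, N-methylmorpholine, THF, −15 °C; then NaBH4, H2O, −15 → 0 °C
Reagents that add atoms: none
Why: Activation as the mixed carbonic anhydride and hydride reduction give the C20 alcohol while NaBH4 leaves the tert-butyl ester and the styrenic alkene alone; the short cold activation limits enolisation at C1.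

**Step 9**
Reactants: 15 tert-butyl (5R)-5-(hydroxymethyl)-4-(TIPS-oxy)-5,6-dihydronaphthalene-2-carboxylate
Product: 16 tert-butyl (5R)-5-[(TBS-oxy)methyl]-4-(TIPS-oxy)-5,6-dihydronaphthalene-2-carboxylate
Conditions: tBuMe2SiCl, imidazole, DMF, 25 °C
Reagents that add atoms: tert-butylchlorodimethylsilane, CC(C)(C)[Si](C)(C)Cl
Why: Silylation of the primary alcohol removes the only acidic O–H before the copper hydride, the lithiated carbenoid and vinyllithium are used.

**Step 10**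
Reactants: 16 tert-butyl (5R)-5-[(TBS-oxy)methyl]-4-(TIPS-oxy)-5,6-dihydronaphthalene-2-carboxylate
Product: 17 tert-butyl (5R,8R)-5-[(TBS-oxy)methyl]-8-(Bpin)-4-(TIPS-oxy)-5,6,7,8-tetrahydronaphthalene-2-carboxylate
Conditions: CuCl (5 mol%), NaOtBu (10 mol%), (S)-DTBM-SEGPHOS (5.5 mol%), HBpin (1.5 equiv), PhMe, 25 °C
Reagents that add atoms: pinacolborane, CC1(C)OBOC1(C)C
Why: Copper-hydride-catalysed Markovnikov hydroboration of a β-substituted vinylarene: syn hydrocupration places copper on benzylic C4 from the face opposite the C1 substituent (held pseudoaxial by peri strain with the C8 silyloxy group), and σ-bond metathesis with HBpin gives the trans C4–B bond with retention; the ligand antipode is taken as the one that reinforces this substrate bias, and its mirror image is used if it proves mismatched.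

**Step 11**
Reactants: 17 tert-butyl (5R,8R)-5-[(TBS-oxy)methyl]-8-(Bpin)-4-(TIPS-oxy)-5,6,7,8-tetrahydronaphthalene-2-carboxylate; 18 ethyl 2,4,6-tri(propan-2-yl)benzoate
Product: 20 tert-butyl (5R,8S)-5-[(TBS-oxy)methyl]-8-[(1R)-1-(Bpin)ethyl]-4-(TIPS-oxy)-5,6,7,8-tetrahydronaphthalene-2-carboxylate, via lithium boronate complex 19 (not isolated)
Conditions: 18, sBuLi, (−)-sparteine, Et2O, −78 °C; then 17, −78 °C; then 35 °C
Reagents that add atoms: none
Why: Lithiation–borylation (reagent-controlled carbenoid homologation of a boronic ester): sparteine-directed removal of the pro-S proton gives the (S)-α-lithio benzoate, which adds to boron with retention, and the anti-periplanar 1,2-shift of C4 (retention at C4, inversion at the carbenoid carbon) forms the C4–C11 bond and sets C11 irrespective of the neighbouring centre.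

**Step 12**
Reactants: 20 tert-butyl (5R,8S)-5-[(TBS-oxy)methyl]-8-[(1R)-1-(Bpin)ethyl]-4-(TIPS-oxy)-5,6,7,8-tetrahydronaphthalene-2-carboxylate
Product: 23 tert-butyl (5R,8S)-8-[(2S)-but-3-en-2-yl]-5-[(TBS-oxy)methyl]-4-(TIPS-oxy)-5,6,7,8-tetrahydronaphthalene-2-carboxylate, via lithium vinylboronate complex 21 (not isolated), via β-iodoalkyl boronic ester 22 (not isolated)
Conditions: CH2=CHLi (from Sn(CH=CH2)4, nBuLi), THF, −78 °C; I2, THF/MeOH, −78 °C; NaOMe, MeOH, −78 → 25 °C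
Reagents that add atoms: vinyllithium, [Li]C=C
Why: Zweifel olefination: iodine activates the vinyl group of the boronate complex, C11 migrates from boron to carbon with retention, and methoxide triggers anti elimination of boron and iodide, forming the C11–C12 bond and the C12=C13 alkene at a temperature the tert-butyl ester tolerates.

**Step 13**
Reactants: 23 tert-butyl (5R,8S)-8-[(2S)-but-3-en-2-yl]-5-[(TBS-oxy)methyl]-4-(TIPS-oxy)-5,6,7,8-tetrahydronaphthalene-2-carboxylate; 24 1-bromo-2-methylprop-1-ene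
Product: 26 tert-butyl (5R,8S)-5-[(TBS-oxy)methyl]-8-[(2S)-6-methylhept-5-en-2-yl]-4-(TIPS-oxy)-5,6,7,8-tetrahydronaphthalene-2-carboxylate, via B-alkyl-9-BBN adduct 25 (not isolated)
Conditions: 9-BBN-H, THF, 25 °C; then 24, PdCl2(dppf) (5 mol%), K3PO4 (aq.), THF/DMF, 50 °C
Reagents that add atoms: none
Why: Anti-Markovnikov hydroboration of the only alkene followed by B-alkyl Suzuki–Miyaura coupling with the alkenyl bromide forms the C13–C14 bond and completes the 6-methylhept-5-en-2-yl chain; any loss of the phenolic silyl group under the aqueous base would only anticipate step 14.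

**Step 14**
Reactants: 26 tert-butyl (5R,8S)-5-[(TBS-oxy)methyl]-8-[(2S)-6-methylhept-5-en-2-yl]-4-(TIPS-oxy)-5,6,7,8-tetrahydronaphthalene-2-carboxylate
Product: 27 tert-butyl (5R,8S)-4-hydroxy-5-(hydroxymethyl)-8-[(2S)-6-methylhept-5-en-2-yl]-5,6,7,8-tetrahydronaphthalene-2-carboxylate
Conditions: Bu4NF (3 equiv), THF, 0 → 25 °C
Reagents that add atoms: none
Why: Fluoride cleaves both the aryl and the alkyl silyl ether and leaves the tert-butyl ester and the trisubstituted alkene untouched.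

**Step 15**
Reactants: 27 tert-butyl (5R,8S)-4-hydroxy-5-(hydroxymethyl)-8-[(2S)-6-methylhept-5-en-2-yl]-5,6,7,8-tetrahydronaphthalene-2-carboxylate
Product: 28 tert-butyl (5R,8S)-4-acetyloxy-5-(acetyloxymethyl)-8-[(2S)-6-methylhept-5-en-2-yl]-5,6,7,8-tetrahydronaphthalene-2-carboxylate
Conditions: Ac2O, pyridine, DMAP (cat.), CH2Cl2, 25 °C
Reagents that add atoms: acetic anhydride, CC(=O)OC(C)=O
Why: DMAP-catalysed acylation of the phenol and the primary alcohol installs both acetates while the carboxyl group is still masked, so no mixed anhydride can form.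

**Step 16**
Reactants: 28 tert-butyl (5R,8S)-4-acetyloxy-5-(acetyloxymethyl)-8-[(2S)-6-methylhept-5-en-2-yl]-5,6,7,8-tetrahydronaphthalene-2-carboxylate
Product: 30 (5R,8S)-4-acetyloxy-5-(acetyloxymethyl)-8-[(2S)-6-methylhept-5-en-2-yl]-5,6,7,8-tetrahydronaphthalene-2-carboxylic acid, via trimethylsilyl ester 29 (not isolated)
Conditions: Me3SiOTf, 2,6-lutidine, CH2Cl2, 0 → 25 °C; then H2O (pH 4 buffer)
Reagents that add atoms: none
Why: Silyl-triflate-mediated cleavage of the tert-butyl ester (O-silylation, loss of 2-methylpropene, hydrolysis of the silyl ester on work-up) is buffered by the pyridine base, so the two acetates and the acid-sensitive trisubstituted alkene should survive.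

**Compound list**
1 | 4-bromo-3,5-dihydroxybenzoic acid | OC(=O)c1cc(O)c(Br)c(O)c1 | starting material
2 | tert-butyl 4-bromo-3,5-dihydroxybenzoate | CC(C)(C)OC(=O)c1cc(O)c(Br)c(O)c1 | intermediate
3 | tert-butyl 4-bromo-3-hydroxy-5-(TIPS-oxy)benzoate | CC(C)(C)OC(=O)c1cc(O)c(Br)c(O[Si](C(C)C)(C(C)C)C(C)C)c1 | intermediate
4 | tert-butyl 4-bromo-3-(TIPS-oxy)-5-(trifluoromethylsulfonyloxy)benzoate | CC(C)(C)OC(=O)c1cc(OS(=O)(=O)C(F)(F)F)c(Br)c(O[Si](C(C)C)(C(C)C)C(C)C)c1 | intermediate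
5 | ethyl bromoacetate | CCOC(=O)CBr | starting material
6 | tert-butyl 4-(2-ethoxy-2-oxoethyl)-3-(TIPS-oxy)-5-(trifluoromethylsulfonyloxy)benzoate | CCOC(=O)Cc1c(OS(=O)(=O)C(F)(F)F)cc(C(=O)OC(C)(C)C)cc1O[Si](C(C)C)(C(C)C)C(C)C | intermediate
7 | tert-butyl 4-(2-ethoxy-2-oxoethyl)-3-formyl-5-(TIPS-oxy)benzoate | CCOC(=O)Cc1c(C=O)cc(C(=O)OC(C)(C)C)cc1O[Si](C(C)C)(C(C)C)C(C)C | intermediate
8 | vinylmagnesium bromide | C=C[Mg]Br | starting material
9 | tert-butyl 4-(2-ethoxy-2-oxoethyl)-3-[(1S)-1-hydroxyprop-2-en-1-yl]-5-(TIPS-oxy)benzoate (formed as its zinc alkoxide) | CCOC(=O)Cc1c([C@@H](O)C=C)cc(C(=O)OC(C)(C)C)cc1O[Si](C(C)C)(C(C)C)C(C)C | intermediate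
10 | tert-butyl (1S)-1-ethenyl-3-oxo-5-(TIPS-oxy)-3,4-dihydro-1H-isochromene-7-carboxylate | C=C[C@@H]1OC(=O)Cc2c(O[Si](C(C)C)(C(C)C)C(C)C)cc(C(=O)OC(C)(C)C)cc21 | intermediate
11 | tert-butyl (1S)-1-ethenyl-5-(TIPS-oxy)-3-(trimethylsilyloxy)-1H-isochromene-7-carboxylate | C=C[C@@H]1OC(O[Si](C)(C)C)=Cc2c(O[Si](C(C)C)(C(C)C)C(C)C)cc(C(=O)OC(C)(C)C)cc21 | intermediate
12 | 6-tert-butyl 1-trimethylsilyl (1R)-8-(TIPS-oxy)-1,2-dihydronaphthalene-1,6-dicarboxylate | C[Si](C)(C)OC(=O)[C@@H]1CC=Cc2cc(C(=O)OC(C)(C)C)cc(O[Si](C(C)C)(C(C)C)C(C)C)c21 | intermediate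
13 | (1R)-6-(tert-butoxycarbonyl)-8-(TIPS-oxy)-1,2-dihydronaphthalene-1-carboxylic acid | OC(=O)[C@@H]1CC=Cc2cc(C(=O)OC(C)(C)C)cc(O[Si](C(C)C)(C(C)C)C(C)C)c21 | intermediate
14 | (1R)-6-(tert-butoxycarbonyl)-8-(TIPS-oxy)-1,2-dihydronaphthalene-1-carboxylic isobutyl carbonic anhydride | CC(C)COC(=O)OC(=O)[C@@H]1CC=Cc2cc(C(=O)OC(C)(C)C)cc(O[Si](C(C)C)(C(C)C)C(C)C)c21 | intermediate
15 | tert-butyl (5R)-5-(hydroxymethyl)-4-(TIPS-oxy)-5,6-dihydronaphthalene-2-carboxylate | OC[C@@H]1CC=Cc2cc(C(=O)OC(C)(C)C)cc(O[Si](C(C)C)(C(C)C)C(C)C)c21 | intermediate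
16 | tert-butyl (5R)-5-[(TBS-oxy)methyl]-4-(TIPS-oxy)-5,6-dihydronaphthalene-2-carboxylate | CC(C)(C)[Si](C)(C)OC[C@@H]1CC=Cc2cc(C(=O)OC(C)(C)C)cc(O[Si](C(C)C)(C(C)C)C(C)C)c21 | intermediate
17 | tert-butyl (5R,8R)-5-[(TBS-oxy)methyl]-8-(Bpin)-4-(TIPS-oxy)-5,6,7,8-tetrahydronaphthalene-2-carboxylate | CC(C)(C)[Si](C)(C)OC[C@@H]1CC[C@@H](B3OC(C)(C)C(C)(C)O3)c2cc(C(=O)OC(C)(C)C)cc(O[Si](C(C)C)(C(C)C)C(C)C)c21 | intermediate
18 | ethyl 2,4,6-tri(propan-2-yl)benzoate | CCOC(=O)c1c(C(C)C)cc(C(C)C)cc1C(C)C | starting material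
19 | lithium boronate complex of 17 carrying the (1S)-1-[2,4,6-tri(propan-2-yl)benzoyloxy]ethyl group on boron | CC(C)(C)[Si](C)(C)OC[C@@H]1CC[C@@H]([B-]3(OC(C)(C)C(C)(C)O3)[C@@H](C)OC(=O)c4c(C(C)C)cc(C(C)C)cc4C(C)C)c2cc(C(=O)OC(C)(C)C)cc(O[Si](C(C)C)(C(C)C)C(C)C)c21.[Li+] | intermediate
20 | tert-butyl (5R,8S)-5-[(TBS-oxy)methyl]-8-[(1R)-1-(Bpin)ethyl]-4-(TIPS-oxy)-5,6,7,8-tetrahydronaphthalene-2-carboxylate | CC(C)(C)[Si](C)(C)OC[C@@H]1CC[C@@H]([C@@H](C)B3OC(C)(C)C(C)(C)O3)c2cc(C(=O)OC(C)(C)C)cc(O[Si](C(C)C)(C(C)C)C(C)C)c21 | intermediate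
21 | lithium B-vinyl boronate complex of 20 | CC(C)(C)[Si](C)(C)OC[C@@H]1CC[C@@H]([C@@H](C)[B-]3(C=C)OC(C)(C)C(C)(C)O3)c2cc(C(=O)OC(C)(C)C)cc(O[Si](C(C)C)(C(C)C)C(C)C)c21.[Li+] | intermediate
22 | tert-butyl (5R,8S)-5-[(TBS-oxy)methyl]-8-[(2S)-4-iodo-3-(Bpin)butan-2-yl]-4-(TIPS-oxy)-5,6,7,8-tetrahydronaphthalene-2-carboxylate (both epimers at the boron-bearing carbon) | CC(C)(C)[Si](C)(C)OC[C@@H]1CC[C@@H]([C@@H](C)C(CI)B3OC(C)(C)C(C)(C)O3)c2cc(C(=O)OC(C)(C)C)cc(O[Si](C(C)C)(C(C)C)C(C)C)c21 | intermediate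
23 | tert-butyl (5R,8S)-8-[(2S)-but-3-en-2-yl]-5-[(TBS-oxy)methyl]-4-(TIPS-oxy)-5,6,7,8-tetrahydronaphthalene-2-carboxylate | CC(C)(C)[Si](C)(C)OC[C@@H]1CC[C@@H]([C@@H](C)C=C)c2cc(C(=O)OC(C)(C)C)cc(O[Si](C(C)C)(C(C)C)C(C)C)c21 | intermediate
24 | 1-bromo-2-methylprop-1-ene | CC(C)=CBr | starting material
25 | tert-butyl (5R,8S)-8-[(2S)-4-(9-borabicyclo[3.3.1]nonan-9-yl)butan-2-yl]-5-[(TBS-oxy)methyl]-4-(TIPS-oxy)-5,6,7,8-tetrahydronaphthalene-2-carboxylate | CC(C)(C)[Si](C)(C)OC[C@@H]1CC[C@@H]([C@@H](C)CCB3C4CCCC3CCC4)c2cc(C(=O)OC(C)(C)C)cc(O[Si](C(C)C)(C(C)C)C(C)C)c21 | intermediate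
26 | tert-butyl (5R,8S)-5-[(TBS-oxy)methyl]-8-[(2S)-6-methylhept-5-en-2-yl]-4-(TIPS-oxy)-5,6,7,8-tetrahydronaphthalene-2-carboxylate | CC(C)(C)[Si](C)(C)OC[C@@H]1CC[C@@H]([C@@H](C)CCC=C(C)C)c2cc(C(=O)OC(C)(C)C)cc(O[Si](C(C)C)(C(C)C)C(C)C)c21 | intermediate
27 | tert-butyl (5R,8S)-4-hydroxy-5-(hydroxymethyl)-8-[(2S)-6-methylhept-5-en-2-yl]-5,6,7,8-tetrahydronaphthalene-2-carboxylate | OC[C@@H]1CC[C@@H]([C@@H](C)CCC=C(C)C)c2cc(C(=O)OC(C)(C)C)cc(O)c21 | intermediate
28 | tert-butyl (5R,8S)-4-acetyloxy-5-(acetyloxymethyl)-8-[(2S)-6-methylhept-5-en-2-yl]-5,6,7,8-tetrahydronaphthalene-2-carboxylate | CC(=O)OC[C@@H]1CC[C@@H]([C@@H](C)CCC=C(C)C)c2cc(C(=O)OC(C)(C)C)cc(OC(C)=O)c21 | intermediate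
29 | trimethylsilyl (5R,8S)-4-acetyloxy-5-(acetyloxymethyl)-8-[(2S)-6-methylhept-5-en-2-yl]-5,6,7,8-tetrahydronaphthalene-2-carboxylate | CC(=O)OC[C@@H]1CC[C@@H]([C@@H](C)CCC=C(C)C)c2cc(C(=O)O[Si](C)(C)C)cc(OC(C)=O)c21 | intermediate
30 | (5R,8S)-4-acetyloxy-5-(acetyloxymethyl)-8-[(2S)-6-methylhept-5-en-2-yl]-5,6,7,8-tetrahydronaphthalene-2-carboxylic acid | CC(=O)OC[C@@H]1CC[C@@H]([C@@H](C)CCC=C(C)C)c2cc(C(=O)O)cc(OC(C)=O)c21 | target

**Step count**
Total steps: 16. Longest linear sequence: 16 steps (1 → 30); 5, 8, 18 and 24 are bought and enter at steps 4, 6, 11 and 13.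

**Steps most likely to fail**

Step 7. What may go wrong: C-silylation of the lactone enolate, ionisation of the benzylic–allylic C–O bond before the new bond forms (loss of chirality transfer), or base-mediated racemisation of the α-aryl silyl ester. The fallback lowers C20 to the aldehyde oxidation level and runs the rearrangement thermally without base. Lactone 10 is reduced with iBu2AlH (PhMe, −78 °C) to the lactol tert-butyl (1S)-1-ethenyl-3-hydroxy-5-(TIPS-oxy)-3,4-dihydro-1H-isochromene-7-carboxylate F1. F1 is dehydrated (MeSO2Cl, Et3N, CH2Cl2, 0 → 25 °C) to the cyclic enol ether tert-butyl (1S)-1-ethenyl-5-(TIPS-oxy)-1H-isochromene-7-carboxylate F2. Heating F2 (PhMe, 100 °C) should bring about the 2-alkenyl-dihydropyran Claisen rearrangement through the same boat arrangement, giving the aldehyde tert-butyl (5R)-5-formyl-4-(TIPS-oxy)-5,6-dihydronaphthalene-2-carboxylate F3. NaBH4 (MeOH, 0 °C) added to the cooled mixture returns the route at alcohol 15, so steps 7 and 8 are replaced.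

Step 4. What may go wrong: palladium inserting into the C–OTf bond instead of the doubly ortho-substituted C–Br bond, giving the wrong arylation site or mixtures. The fallback reverses the order of the two couplings and masks the aldehyde as a styrene. From 4, a triflate-selective Stille coupling (Bu3SnCH=CH2, PdCl2(PPh3)2, LiCl, DMF, 60 °C) should give tert-butyl 4-bromo-3-ethenyl-5-(TIPS-oxy)benzoate F4. With no sulfonate left, the same zinc enolate arylation at the bromide gives tert-butyl 3-ethenyl-4-(2-ethoxy-2-oxoethyl)-5-(TIPS-oxy)benzoate F5. Ozonolysis of the styrene (O3, CH2Cl2, −78 °C; Me2S) returns the route at aldehyde 7, replacing steps 4 and 5.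

Step 10. What may go wrong: poor facial discrimination in the hydrocupration (cis C4–B bond) or boron delivery to C3. The fallback sets C4 by asymmetric hydroformylation and C11 by a copper-catalysed allylic methylation. From 16, Rh(acac)(CO)2 with the matched BINAPHOS antipode (CO/H2 1:1, 20 bar, PhH, 60 °C) should give the benzylic aldehyde tert-butyl (5R,8R)-5-[(TBS-oxy)methyl]-8-formyl-4-(TIPS-oxy)-5,6,7,8-tetrahydronaphthalene-2-carboxylate F6. Horner–Wadsworth–Emmons olefination ((EtO)2P(O)CH2CO2Et, LiCl, iPr2NEt, MeCN) gives the enoate tert-butyl (5R,8S)-5-[(TBS-oxy)methyl]-8-[(1E)-3-ethoxy-3-oxoprop-1-en-1-yl]-4-(TIPS-oxy)-5,6,7,8-tetrahydronaphthalene-2-carboxylate F7. iBu2AlH (CH2Cl2, −78 °C) gives the allylic alcohol tert-butyl (5R,8S)-5-[(TBS-oxy)methyl]-8-[(1E)-3-hydroxyprop-1-en-1-yl]-4-(TIPS-oxy)-5,6,7,8-tetrahydronaphthalene-2-carboxylate F8. CBr4/PPh3 gives the allylic bromide tert-butyl (5R,8S)-8-[(1E)-3-bromoprop-1-en-1-yl]-5-[(TBS-oxy)methyl]-4-(TIPS-oxy)-5,6,7,8-tetrahydronaphthalene-2-carboxylate F9. An SN2'-selective allylic alkylation (CuBr·SMe2, the Taniaphos antipode giving the (S)-configured branched product, MeMgBr, CH2Cl2, −75 °C) then returns the route at alkene 23, replacing steps 10 to 12.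

**Further compounds**
F1 | step 7 | tert-butyl (1S)-1-ethenyl-3-hydroxy-5-(TIPS-oxy)-3,4-dihydro-1H-isochromene-7-carboxylate | C=C[C@@H]1OC(O)Cc2c(O[Si](C(C)C)(C(C)C)C(C)C)cc(C(=O)OC(C)(C)C)cc21
F2 | step 7 | tert-butyl (1S)-1-ethenyl-5-(TIPS-oxy)-1H-isochromene-7-carboxylate | C=C[C@@H]1OC=Cc2c(O[Si](C(C)C)(C(C)C)C(C)C)cc(C(=O)OC(C)(C)C)cc21
F3 | step 7 | tert-butyl (5R)-5-formyl-4-(TIPS-oxy)-5,6-dihydronaphthalene-2-carboxylate | O=C[C@@H]1CC=Cc2cc(C(=O)OC(C)(C)C)cc(O[Si](C(C)C)(C(C)C)C(C)C)c21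
F4 | step 4 | tert-butyl 4-bromo-3-ethenyl-5-(TIPS-oxy)benzoate | C=Cc1cc(C(=O)OC(C)(C)C)cc(O[Si](C(C)C)(C(C)C)C(C)C)c1Br
F5 | step 4 | tert-butyl 3-ethenyl-4-(2-ethoxy-2-oxoethyl)-5-(TIPS-oxy)benzoate | CCOC(=O)Cc1c(C=C)cc(C(=O)OC(C)(C)C)cc1O[Si](C(C)C)(C(C)C)C(C)C
F6 | step 10 | tert-butyl (5R,8R)-5-[(TBS-oxy)methyl]-8-formyl-4-(TIPS-oxy)-5,6,7,8-tetrahydronaphthalene-2-carboxylate | CC(C)(C)[Si](C)(C)OC[C@@H]1CC[C@@H](C=O)c2cc(C(=O)OC(C)(C)C)cc(O[Si](C(C)C)(C(C)C)C(C)C)c21
F7 | step 10 | tert-butyl (5R,8S)-5-[(TBS-oxy)methyl]-8-[(1E)-3-ethoxy-3-oxoprop-1-en-1-yl]-4-(TIPS-oxy)-5,6,7,8-tetrahydronaphthalene-2-carboxylate | CC(C)(C)[Si](C)(C)OC[C@@H]1CC[C@@H](/C=C/C(=O)OCC)c2cc(C(=O)OC(C)(C)C)cc(O[Si](C(C)C)(C(C)C)C(C)C)c21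
F8 | step 10 | tert-butyl (5R,8S)-5-[(TBS-oxy)methyl]-8-[(1E)-3-hydroxyprop-1-en-1-yl]-4-(TIPS-oxy)-5,6,7,8-tetrahydronaphthalene-2-carboxylate | CC(C)(C)[Si](C)(C)OC[C@@H]1CC[C@@H](/C=C/CO)c2cc(C(=O)OC(C)(C)C)cc(O[Si](C(C)C)(C(C)C)C(C)C)c21
F9 | step 10 | tert-butyl (5R,8S)-8-[(1E)-3-bromoprop-1-en-1-yl]-5-[(TBS-oxy)methyl]-4-(TIPS-oxy)-5,6,7,8-tetrahydronaphthalene-2-carboxylate | CC(C)(C)[Si](C)(C)OC[C@@H]1CC[C@@H](/C=C/CBr)c2cc(C(=O)OC(C)(C)C)cc(O[Si](C(C)C)(C(C)C)C(C)C)c21
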